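Every mole of solid substrate charged stays on the books, as solid, as dissolved starting material, as target or as isomer of the product; the seed of target adds a small entry of its own. You keep this ledger on the limiting reagent, the solid substrate, in fractions of the charge.

| setting | birch | alder | north | north-west | east |
|---|---|---|---|---|---|
| solid substrate | 0.10 M | 0.10 M | 0.10 M | 0.10 M | 0.10 M |
| target | 0.50 mM | 0.75 mM | 1.00 mM | 1.00 mM | 1.00 mM |
| temperature | 45 °C | 60 °C |  | 70 °C | 50 °C |
| remark | run made earlier | run made earlier | at 50 °C until 3.0 h, from then on at 70 °C |  |  |
| time |  |  | 15 h | 15 h | 15 h |

| run | time / h | target / % | isomer of the product / % |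
|---|---|---|---|
| birch | 15.0 | 81.8 | 19.0 |
| birch | 30.0 | 54.9 | 45.4 |
| birch | 48.0 | 34.6 | 66.5 |
| birch | 72.0 | 17.3 | 82.0 |
| alder | 2.50 | 16.4 | 1.5 |
| alder | 8.00 | 61.7 | 38.1 |
| alder | 12.0 | 35.1 | 66.0 |
| alder | 20.0 | 11.0 | 89.4 |
| alder | 30.0 | 3.2 | 98.3 |

(each reading ± 0.5 percentage points)

- given per volume of solution although it is solid: solid substrate
- steps that have been proposed: starting material -> target; solid substrate <-> starting material; target <-> isomer of the product; starting material + target -> 2 target
- at the start none of the solid substrate is in solution
- what has only dissolved of solid substrate counts as not reacted

1. which flask leads in share of target in all that became target or isomer of the product ("all alike" within 1.5 percentage points) (north / north-west / east / all alike)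
2. share of target in all that became target or isomer of the product, north
3. share of target in all that became target or isomer of the product, north-west
4. share of target in all that became target or isomer of the product, east

In birch, target plus isomer of the product stand at 101 % at 15.0 h, and in alder at 99.8 % at 8.00 h. From those readings on, the one transfer visible in the ledger is target to isomer of the product. So I take the filling as finished and reckon with what stays free. The target readings fall first-order, at 0.0273 h⁻¹ in birch and 0.144 h⁻¹ in alder. Interpolating ln k in temperature gives the share clock, the first-order constant at which the share of target falls once the filling is over, at 50 °C: 0.0474 h⁻¹.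

Running each clock back to a share of one gives a start date, when the charge might have appeared as target at once: 7.34 h in birch and 4.65 h in alder. I ignore their different seeds and carry this on to 6.44 h for east and 2.86 h for north-west. East then keeps 66.6 %. At 70 °C the constant extrapolates to 0.435 h⁻¹, and a bare exponential for north-west gives 0.508 %. This count has no back step in it, though the step between target and isomer of the product is proposed both ways, so I hold the figure as a low estimate, not as what north-west keeps. North, charged pro rata for its cool hours, starts at 4.53 h, and the same bare exponential gives 1.05 %, again a low estimate. East stands far above both estimates.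

The forecast also names east, with 64 % (58 % to 70 %) there, 2.2 % in north and 1.7 % in north-west: “Afterwards target decays first-order to isomer, towards an equilibrium near 1% target.” My east lies above its value, and my bare exponentials for the hot flasks lie below its values.

The flasks give east in the lead, with 63.7 % there, 2.79 % in north and 2.02 % in north-west.

    starting material → target (k = 8.30 × 10⁻⁵ h⁻¹, Ea = 123 kJ mol⁻¹)
    solid substrate ⇌ starting material, rate k2*(cs2 - [starting material]) while solid is left; crystals form when [starting material] > cs2 (solubility = 11.0 mM, k = 1.70 h⁻¹)
    target ⇌ isomer of the product (K = 110, k = 0.420 h⁻¹, Ea = 100 kJ mol⁻¹, ΔH = −45.0 kJ mol⁻¹)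
    starting material + target → 2 target (k = 410 M⁻¹ h⁻¹, Ea = 53.0 kJ mol⁻¹)
    (constants at 70 °C)

Now read east later, at 40 h, with amounts and temperature held. At 15.0 h east holds 0 % solid substrate, so the clock runs from 63.7 % through the next 25.0 h and leaves 19.5 %. That neighbouring flask gives 19.3 %, with target at 19.5 % and isomer of the product at 81.5 %.

The numbers in the tables were computed for an exercise; scatter was added.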